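Side-chain carbons are numbered C1' (on C3 of the quinone ring) to C32'. The retrosynthesis first masks the quinone ring as its 1,4-dimethyl ether, then cuts C9'–C10' and C11'–CH3 in one operation: in the E alkene C10'=C11' the methyl on C11' is cis to C9', so this alkene is the syn adduct of CH3 and C9' across a terminal alkyne C10'≡C11'.
Three components result: a C28 pentaenyne (C10'–C32'), Me3Al and a primary homoallylic iodide (C1'–C9' on the dimethoxynaphthalene); they are joined in one pot by zirconium-catalysed methylalumination, Al-to-Zn exchange and palladium-catalysed alkenyl–alkyl coupling.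
The enyne is cut further at C13'–C14' (the same alkyne-to-E-alkene logic in its established two-flask form: alkenyl iodide plus a C4 alkynylzinc) and at C16'–C17' (propargylation of geranylgeranyl bromide).
The iodide is cut at C3–C1' (aryl Grignard plus geranyl bromide) and at C8'–C9' (methylenation of the enal made by allylic oxidation of the terminal E-methyl group; hydroboration and iodination then make C9' electrophilic).
Forward order: geranylgeraniol → C23 enyne → alkenyl iodide → C28 enyne; menadione → bromo dimethyl ether → geranyl arene → enal → triene → alcohol → iodide; three-component union; oxidative demethylation to the quinone.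
There are no stereocentres; the E alkene at C2' comes from geranyl bromide, that at C6' from the allylic oxidation, those at C18', C22' and C26' from geranylgeraniol, and those at C14' and C10' from syn carboalumination followed by C–C bond formation with retention.

Key step: step 14

Assumption: geranylgeraniol and geranyl bromide are bought as the all-E isomers, so four of the seven E alkenes are carried in from the starting materials and are never exposed to isomerising conditions.

Step 1
Reactants: 1 (2E,6E,10E)-geranylgeraniol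
Product: 2 (2E,6E,10E)-geranylgeranyl bromide
Conditions: PBr3 (0.4 equiv), Et2O, −10 °C
Reagents that add atoms: phosphorus tribromide, BrP(Br)Br
Why: Bromination of a primary allylic alcohol through its phosphite ester is an SN2 displacement at C17' that should leave the E alkenes and the allylic position unrearranged at low temperature.

Step 2
Reactants: 2 (2E,6E,10E)-geranylgeranyl bromide; 3 1-(trimethylsilyl)propyne
Product: 5 trimethyl[(5E,9E,13E)-6,10,14,18-tetramethylnonadeca-5,9,13,17-tetraen-1-yn-1-yl]silane, via lithiated silylpropyne 4 (not isolated)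
Conditions: n-BuLi, THF, −78 → −20 °C (3 → 4); then 2, −78 °C → rt
Reagents that add atoms: n-butyllithium, [Li]CCCC (lithium of 4 only)
Why: Propargylic C-alkylation of lithiated 1-(trimethylsilyl)propyne: the bulky silyl group steers the ambident anion to react at its CH2 terminus in an SN2 displacement of the primary allylic bromide, which should form C16'–C17' without touching the E alkenes.

Step 3
Reactants: 5 trimethyl[(5E,9E,13E)-6,10,14,18-tetramethylnonadeca-5,9,13,17-tetraen-1-yn-1-yl]silane
Product: 6 (5E,9E,13E)-6,10,14,18-tetramethylnonadeca-5,9,13,17-tetraen-1-yne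
Conditions: K2CO3 (cat.), MeOH/THF, rt
Reagents that add atoms: none
Why: Base-catalysed methanolysis of the C(sp)–Si bond (protodesilylation) should free the terminal alkyne needed for carbometalation.

Step 4
Reactants: 6 (5E,9E,13E)-6,10,14,18-tetramethylnonadeca-5,9,13,17-tetraen-1-yne
Product: 8 (1E,5E,9E,13E)-1-iodo-2,6,10,14,18-pentamethylnonadeca-1,5,9,13,17-pentaene, via alkenylalane 7 (not isolated)
Conditions: Me3Al (2 equiv), Cp2ZrCl2 (0.25 equiv), CH2Cl2, 0 °C → rt; then I2, THF, −30 → 0 °C
Reagents that add atoms: trimethylaluminium, C[Al](C)C (the methyl group on C15'; aluminium of 7 only); iodine, II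
Why: Zirconium-catalysed carboalumination (methylalumination) adds CH3 to the internal and Al to the terminal alkyne carbon in a syn fashion and iodinolysis of the C–Al bond occurs with retention, so the C14'=C15' alkene should form as the E isomer while the isolated trisubstituted alkenes stay inert.

Step 5
Reactants: 8 (1E,5E,9E,13E)-1-iodo-2,6,10,14,18-pentamethylnonadeca-1,5,9,13,17-pentaene; 9 (4-bromobut-1-yn-1-yl)trimethylsilane
Product: 11 trimethyl[(5E,9E,13E,17E)-6,10,14,18,22-pentamethyltricosa-5,9,13,17,21-pentaen-1-yn-1-yl]silane, via alkylzinc bromide 10 (not isolated)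
Conditions: 9, Zn dust, LiCl, THF, 50 °C (→ 10); then 8, Pd(PPh3)4 (3 mol%), THF, rt → 40 °C
Reagents that add atoms: zinc, [Zn] (in 10 only)
Why: Negishi coupling: the primary alkylzinc bromide from LiCl-assisted zinc insertion transmetalates to the alkenylpalladium iodide formed from zerovalent palladium, and reductive elimination should join C13' to C14' with retention of the E geometry.

Step 6
Reactants: 11 trimethyl[(5E,9E,13E,17E)-6,10,14,18,22-pentamethyltricosa-5,9,13,17,21-pentaen-1-yn-1-yl]silane
Product: 12 (5E,9E,13E,17E)-6,10,14,18,22-pentamethyltricosa-5,9,13,17,21-pentaen-1-yne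
Conditions: K2CO3 (cat.), MeOH/THF, rt
Reagents that add atoms: none
Why: Base-catalysed protodesilylation of the alkynylsilane should give the terminal alkyne C10'≡C11' for the fragment union.

Step 7
Reactants: 13 menadione (2-methylnaphthalene-1,4-dione)
Product: 15 1,4-dimethoxy-2-methylnaphthalene, via menadiol 14 (not isolated)
Conditions: Na2S2O4, n-Bu4NBr (cat.), THF/H2O, rt; then KOH (aq), Me2SO4, 0 °C → rt
Reagents that add atoms: dimethyl sulfate, COS(=O)(=O)OC
Why: Reductive methylation: dithionite reduces the quinone to the hydroquinone, whose phenoxides are O-methylated (Williamson ether synthesis), which should mask the quinone ring as an arene that tolerates organometallic reagents.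

Step 8
Reactants: 15 1,4-dimethoxy-2-methylnaphthalene
Product: 16 2-bromo-1,4-dimethoxy-3-methylnaphthalene
Conditions: Br2, CH2Cl2, 0 °C
Reagents that add atoms: bromine, BrBr
Why: Electrophilic aromatic bromination should occur only at C3, the one free position of the ring activated by two methoxy groups and the methyl group.

Step 9
Reactants: 16 2-bromo-1,4-dimethoxy-3-methylnaphthalene; 17 geranyl bromide ((2E)-1-bromo-3,7-dimethylocta-2,6-diene)
Product: 19 2-[(2E)-3,7-dimethylocta-2,6-dien-1-yl]-1,4-dimethoxy-3-methylnaphthalene, via arylmagnesium bromide 18 (not isolated)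
Conditions: Mg, THF, 50 °C (16 → 18); then CuBr·SMe2 (5 mol%), 17, −20 °C → rt
Reagents that add atoms: magnesium, [Mg] (in 18 only)
Why: Copper-catalysed allylic substitution of a Grignard reagent: the aryl group should displace the primary bromide at the alpha carbon (SN2), so the C3–C1' bond forms with the E geometry of geranyl bromide intact.

Step 10
Reactants: 19 2-[(2E)-3,7-dimethylocta-2,6-dien-1-yl]-1,4-dimethoxy-3-methylnaphthalene
Product: 21 (2E,6E)-8-(1,4-dimethoxy-3-methylnaphthalen-2-yl)-2,6-dimethylocta-2,6-dienal, via allylic alcohol 20 (not isolated)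
Conditions: SeO2 (0.5 equiv), t-BuOOH (2 equiv), salicylic acid (10 mol%), CH2Cl2, 0 °C → rt; aqueous wash; then MnO2, CH2Cl2, rt
Reagents that add atoms: tert-butyl hydroperoxide, CC(C)(C)OO (the oxygen of 20 and 21, passed on through SeO2, O=[Se]=O)
Why: Selenium dioxide allylic oxidation (ene reaction followed by a 2,3-sigmatropic shift) selects the E-methyl group of the terminal, least hindered trisubstituted alkene, and MnO2 oxidation of the allylic alcohol should funnel the alcohol and any aldehyde already formed into the (E)-enal.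

Step 11
Reactants: 21 (2E,6E)-8-(1,4-dimethoxy-3-methylnaphthalen-2-yl)-2,6-dimethylocta-2,6-dienal
Product: 22 2-[(2E,6E)-3,7-dimethylnona-2,6,8-trien-1-yl]-1,4-dimethoxy-3-methylnaphthalene
Conditions: Ph3PCH3Br, KN(SiMe3)2, THF, −78 → 0 °C
Reagents that add atoms: methyltriphenylphosphonium bromide, C[P+](c1ccccc1)(c1ccccc1)c1ccccc1.[Br-]
Why: Wittig methylenation with the non-stabilised ylide should turn the aldehyde carbon C8' into the vinyl group C8'=C9' without affecting the trisubstituted C6'=C7' geometry.

Step 12
Reactants: 22 2-[(2E,6E)-3,7-dimethylnona-2,6,8-trien-1-yl]-1,4-dimethoxy-3-methylnaphthalene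
Product: 24 (3E,7E)-9-(1,4-dimethoxy-3-methylnaphthalen-2-yl)-3,7-dimethylnona-3,7-dien-1-ol, via B-alkyl-9-BBN 23 (not isolated)
Conditions: 9-BBN (1.1 equiv), THF, 0 °C → rt; then NaOH (aq), H2O2, 0 °C → rt
Reagents that add atoms: 9-borabicyclo[3.3.1]nonane, B1C2CCCC1CCC2 (boron and bicyclic carbons of 23 only); hydrogen peroxide, OO (the oxygen of 24)
Why: Hydroboration–oxidation: the bulky 9-BBN should add anti-Markovnikov to the monosubstituted C8'=C9' alkene much faster than to the trisubstituted alkenes, and alkaline peroxide oxidation then gives the primary alcohol at C9'.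

Step 13
Reactants: 24 (3E,7E)-9-(1,4-dimethoxy-3-methylnaphthalen-2-yl)-3,7-dimethylnona-3,7-dien-1-ol
Product: 25 2-[(2E,6E)-9-iodo-3,7-dimethylnona-2,6-dien-1-yl]-1,4-dimethoxy-3-methylnaphthalene
Conditions: PPh3, I2, imidazole, CH2Cl2, 0 °C → rt
Reagents that add atoms: iodine, II
Why: Appel-type iodination: the alkoxyphosphonium ion formed from PPh3/I2 should be displaced by iodide in an SN2 reaction at the primary carbon, with imidazole as the acid scavenger.

Step 14
Reactants: 12 (5E,9E,13E,17E)-6,10,14,18,22-pentamethyltricosa-5,9,13,17,21-pentaen-1-yne; 25 2-[(2E,6E)-9-iodo-3,7-dimethylnona-2,6-dien-1-yl]-1,4-dimethoxy-3-methylnaphthalene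
Product: 28 1,4-dimethoxy-2-methyl-3-[(2E,6E,10E,14E,18E,22E,26E)-3,7,11,15,19,23,27,31-octamethyldotriaconta-2,6,10,14,18,22,26,30-octaen-1-yl]naphthalene, via alkenylalane 26 (not isolated), via alkenylzinc chloride 27 (not isolated)
Conditions: 12 (1.3 equiv), Me3Al (2.0 equiv), Cp2ZrCl2 (0.25 equiv), CH2Cl2, 0 °C → rt; volatiles removed in vacuo; ZnCl2 (1.0 equiv per alane), THF, 0 °C; then 25 (1.0 equiv), Pd2(dba)3 (2 mol%), P(c-C5H9)3 (8 mol%), N-methylimidazole (1.2 equiv), THF/NMP, 60 °C
Reagents that add atoms: trimethylaluminium, C[Al](C)C (the methyl group on C11' of 28; aluminium of 26 only); zinc dichloride, Cl[Zn]Cl (zinc and chlorine of 27 only)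
Why: Proposed new method: zirconium-catalysed methylalumination adds CH3 (to C11') and Al (to C10') syn across the terminal alkyne of 12 to give alane 26, Al-to-Zn exchange with ZnCl2 gives alkenylzinc 27, and zerovalent palladium carrying the bulky, electron-rich P(c-C5H9)3 inserts into the primary C9'–I bond of 25 by an SN2-type oxidative addition, takes over the alkenyl group by transmetalation and forms the C9'–C10' bond by reductive elimination. The closest known reaction types are the one-pot carboalumination/palladium- or nickel-catalysed coupling of such alkenylalanes with aryl, alkenyl, allylic and benzylic halides and the palladium/trialkylphosphine Negishi coupling of alkenylzinc halides with unactivated primary alkyl iodides; their merger, with a β-hydrogen-bearing alkyl iodide as the electrophile for a carboalumination-derived alkenyl metal, is the untested part. No ring is closed and no stereocentre is formed; the only stereochemical element, the E geometry of C10'=C11', is fixed by the syn addition and carried through Al-to-Zn exchange, transmetalation and reductive elimination, all of which retain alkenyl configuration. The regioselectivity of the methyl transfer follows from placing the metal on the unhindered terminal carbon C10', and the seven alkenes already present and the aryl methyl ethers are inert to Me3Al/Cp2ZrCl2. The step needs alkenyl-over-methyl transfer and coupling faster than β-hydride elimination from the homoallylic alkylpalladium iodide: the first should be secured by stripping excess Me3Al and limiting ZnCl2 to one equivalent (the sp2 group exchanges fastest), the second by the hindered trialkylphosphine and the N-methylimidazole-activated zinc reagent, which speed transmetalation and reductive elimination.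

Step 15
Reactants: 28 1,4-dimethoxy-2-methyl-3-[(2E,6E,10E,14E,18E,22E,26E)-3,7,11,15,19,23,27,31-octamethyldotriaconta-2,6,10,14,18,22,26,30-octaen-1-yl]naphthalene
Product: 29 menaquinone-8
Conditions: (NH4)2Ce(NO3)6 (2.5 equiv), MeCN/H2O/CH2Cl2, 0 °C
Reagents that add atoms: water, O (the two carbonyl oxygens)
Why: Oxidative demethylation with tetravalent cerium: two one-electron oxidations of the electron-rich dialkoxyarene with ipso attack of water should release two molecules of methanol and unveil the quinone at 0 °C, conditions that isolated trisubstituted alkenes are expected to survive.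

Compound list
1 | (2E,6E,10E)-geranylgeraniol, (2E,6E,10E)-3,7,11,15-tetramethylhexadeca-2,6,10,14-tetraen-1-ol | CC(C)=CCC/C(C)=C/CC/C(C)=C/CC/C(C)=C/CO | starting material
2 | (2E,6E,10E)-geranylgeranyl bromide, (2E,6E,10E)-1-bromo-3,7,11,15-tetramethylhexadeca-2,6,10,14-tetraene | CC(C)=CCC/C(C)=C/CC/C(C)=C/CC/C(C)=C/CBr | intermediate
3 | 1-(trimethylsilyl)propyne | CC#C[Si](C)(C)C | starting material
4 | 3-lithio-1-(trimethylsilyl)propyne (formed in the flask) | [Li]CC#C[Si](C)(C)C | intermediate
5 | trimethyl[(5E,9E,13E)-6,10,14,18-tetramethylnonadeca-5,9,13,17-tetraen-1-yn-1-yl]silane | CC(C)=CCC/C(C)=C/CC/C(C)=C/CC/C(C)=C/CCC#C[Si](C)(C)C | intermediate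
6 | (5E,9E,13E)-6,10,14,18-tetramethylnonadeca-5,9,13,17-tetraen-1-yne | CC(C)=CCC/C(C)=C/CC/C(C)=C/CC/C(C)=C/CCC#C | intermediate
7 | dimethyl[(1E,5E,9E,13E)-2,6,10,14,18-pentamethylnonadeca-1,5,9,13,17-pentaen-1-yl]alane (formed in the flask) | CC(C)=CCC/C(C)=C/CC/C(C)=C/CC/C(C)=C/CC/C(C)=C/[Al](C)C | intermediate
8 | (1E,5E,9E,13E)-1-iodo-2,6,10,14,18-pentamethylnonadeca-1,5,9,13,17-pentaene | CC(C)=CCC/C(C)=C/CC/C(C)=C/CC/C(C)=C/CC/C(C)=C/I | intermediate
9 | (4-bromobut-1-yn-1-yl)trimethylsilane | BrCCC#C[Si](C)(C)C | starting material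
10 | bromo[4-(trimethylsilyl)but-3-yn-1-yl]zinc (formed in the flask) | Br[Zn]CCC#C[Si](C)(C)C | intermediate
11 | trimethyl[(5E,9E,13E,17E)-6,10,14,18,22-pentamethyltricosa-5,9,13,17,21-pentaen-1-yn-1-yl]silane | CC(C)=CCC/C(C)=C/CC/C(C)=C/CC/C(C)=C/CC/C(C)=C/CCC#C[Si](C)(C)C | intermediate
12 | (5E,9E,13E,17E)-6,10,14,18,22-pentamethyltricosa-5,9,13,17,21-pentaen-1-yne | CC(C)=CCC/C(C)=C/CC/C(C)=C/CC/C(C)=C/CC/C(C)=C/CCC#C | intermediate
13 | menadione, 2-methylnaphthalene-1,4-dione | CC1=CC(=O)c2ccccc2C1=O | starting material
14 | menadiol, 2-methylnaphthalene-1,4-diol (formed in the flask) | Cc1cc(O)c2ccccc2c1O | intermediate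
15 | 1,4-dimethoxy-2-methylnaphthalene | COc1cc(C)c(OC)c2ccccc12 | intermediate
16 | 2-bromo-1,4-dimethoxy-3-methylnaphthalene | COc1c(Br)c(C)c(OC)c2ccccc12 | intermediate
17 | geranyl bromide, (2E)-1-bromo-3,7-dimethylocta-2,6-diene | CC(C)=CCC/C(C)=C/CBr | starting material
18 | (1,4-dimethoxy-3-methylnaphthalen-2-yl)magnesium bromide (formed in the flask) | COc1c([Mg]Br)c(C)c(OC)c2ccccc12 | intermediate
19 | 2-[(2E)-3,7-dimethylocta-2,6-dien-1-yl]-1,4-dimethoxy-3-methylnaphthalene | CC(C)=CCC/C(C)=C/Cc1c(C)c(OC)c2ccccc2c1OC | intermediate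
20 | (2E,6E)-8-(1,4-dimethoxy-3-methylnaphthalen-2-yl)-2,6-dimethylocta-2,6-dien-1-ol (formed in the flask) | OC/C(C)=C/CC/C(C)=C/Cc1c(C)c(OC)c2ccccc2c1OC | intermediate
21 | (2E,6E)-8-(1,4-dimethoxy-3-methylnaphthalen-2-yl)-2,6-dimethylocta-2,6-dienal | O=C/C(C)=C/CC/C(C)=C/Cc1c(C)c(OC)c2ccccc2c1OC | intermediate
22 | 2-[(2E,6E)-3,7-dimethylnona-2,6,8-trien-1-yl]-1,4-dimethoxy-3-methylnaphthalene | C=C/C(C)=C/CC/C(C)=C/Cc1c(C)c(OC)c2ccccc2c1OC | intermediate
23 | 9-[(3E,7E)-9-(1,4-dimethoxy-3-methylnaphthalen-2-yl)-3,7-dimethylnona-3,7-dien-1-yl]-9-borabicyclo[3.3.1]nonane (formed in the flask) | B1(CC/C(C)=C/CC/C(C)=C/Cc2c(C)c(OC)c3ccccc3c2OC)C2CCCC1CCC2 | intermediate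
24 | (3E,7E)-9-(1,4-dimethoxy-3-methylnaphthalen-2-yl)-3,7-dimethylnona-3,7-dien-1-ol | OCC/C(C)=C/CC/C(C)=C/Cc1c(C)c(OC)c2ccccc2c1OC | intermediate
25 | 2-[(2E,6E)-9-iodo-3,7-dimethylnona-2,6-dien-1-yl]-1,4-dimethoxy-3-methylnaphthalene | ICC/C(C)=C/CC/C(C)=C/Cc1c(C)c(OC)c2ccccc2c1OC | intermediate
26 | dimethyl[(1E,5E,9E,13E,17E)-2,6,10,14,18,22-hexamethyltricosa-1,5,9,13,17,21-hexaen-1-yl]alane (formed in the flask) | CC(C)=CCC/C(C)=C/CC/C(C)=C/CC/C(C)=C/CC/C(C)=C/CC/C(C)=C/[Al](C)C | intermediate
27 | chloro[(1E,5E,9E,13E,17E)-2,6,10,14,18,22-hexamethyltricosa-1,5,9,13,17,21-hexaen-1-yl]zinc (formed in the flask) | CC(C)=CCC/C(C)=C/CC/C(C)=C/CC/C(C)=C/CC/C(C)=C/CC/C(C)=C/[Zn]Cl | intermediate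
28 | 1,4-dimethoxy-2-methyl-3-[(2E,6E,10E,14E,18E,22E,26E)-3,7,11,15,19,23,27,31-octamethyldotriaconta-2,6,10,14,18,22,26,30-octaen-1-yl]naphthalene | CC(C)=CCC/C(C)=C/CC/C(C)=C/CC/C(C)=C/CC/C(C)=C/CC/C(C)=C/CC/C(C)=C/CC/C(C)=C/Cc1c(C)c(OC)c2ccccc2c1OC | intermediate
29 | menaquinone-8, 2-methyl-3-[(2E,6E,10E,14E,18E,22E,26E)-3,7,11,15,19,23,27,31-octamethyldotriaconta-2,6,10,14,18,22,26,30-octaen-1-yl]naphthalene-1,4-dione | CC(C)=CCC/C(C)=C/CC/C(C)=C/CC/C(C)=C/CC/C(C)=C/CC/C(C)=C/CC/C(C)=C/CC/C(C)=C/CC1=C(C)C(=O)c2ccccc2C1=O | target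

Total step count: 15.
Longest linear sequence: 9 steps (steps 7–13, 14, 15, from menadione); the other branch is steps 1–6, joining at step 14.

Steps most likely to fail

Step 14 (carries the label). The alkylpalladium iodide formed from 25 may undergo β-hydride elimination before it meets the alkenylzinc reagent (this would return triene 22), and a methyl group may be transferred from aluminium or zinc in place of the alkenyl group. The fallback uses known chemistry with the polarity reversed; it sets out from alkyne 12 and triene 22 and comes back to the route at 28. Alkyne 12 is carboaluminated as in step 14 to alane 26, which is quenched with I2 (THF, −30 °C) to give (1E,5E,9E,13E,17E)-1-iodo-2,6,10,14,18,22-hexamethyltricosa-1,5,9,13,17,21-hexaene F1. Triene 22 is hydroborated with 9-BBN to borane 23 as in step 12, and 23 and F1 are joined in the same flask by B-alkyl Suzuki–Miyaura coupling (PdCl2(dppf), aqueous NaOH, THF, rt). In this order the alkyl group reaches palladium only after the alkenyl group is already bound, so reductive elimination should outrun β-hydride elimination.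

Step 10. The allylic oxidation may lose site selectivity (attack at the allylic positions of the internal C2'=C3' alkene or at the benzylic C1' position) or stall at low conversion. The fallback replaces C–H oxidation by olefin cross-metathesis; it sets out from 19 and comes back at 21. Compound 19 is treated with methacrolein and the second-generation Grubbs catalyst (CH2Cl2, 40 °C). The terminal isopropylidene group should exchange with methacrolein with loss of 2-methylpropene to give the (E)-enal 21 directly, whereas the internal trisubstituted alkene, flanked by the arylmethyl group, is too hindered to react. This fallback makes no compound outside the list (entry F0).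

Step 12. The hydroboration may lose chemoselectivity (1,4-addition across the diene, or attack at a trisubstituted alkene), which would give regioisomeric alcohols. The fallback introduces C9' as a nucleophile; it sets out from allylic alcohol 20 (taken off after the SeO2 stage of step 10) and comes back at 24. Alcohol 20 is converted with PBr3 (Et2O, −10 °C) into 2-[(2E,6E)-8-bromo-3,7-dimethylocta-2,6-dien-1-yl]-1,4-dimethoxy-3-methylnaphthalene F2. Coupling of F2 with (isopropoxydimethylsilyl)methylmagnesium chloride (Li2CuCl4 cat., THF, 0 °C; SN2 at the primary allylic carbon) should give [(3E,7E)-9-(1,4-dimethoxy-3-methylnaphthalen-2-yl)-3,7-dimethylnona-3,7-dien-1-yl]dimethyl(propan-2-yloxy)silane F3. Tamao oxidation of F3 (H2O2, KF, KHCO3, THF/MeOH, rt) then gives alcohol 24.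

Further compounds
F1 | step 14 | (1E,5E,9E,13E,17E)-1-iodo-2,6,10,14,18,22-hexamethyltricosa-1,5,9,13,17,21-hexaene | CC(C)=CCC/C(C)=C/CC/C(C)=C/CC/C(C)=C/CC/C(C)=C/CC/C(C)=C/I
F0 | step 10 | none | none
F2 | step 12 | 2-[(2E,6E)-8-bromo-3,7-dimethylocta-2,6-dien-1-yl]-1,4-dimethoxy-3-methylnaphthalene | BrC/C(C)=C/CC/C(C)=C/Cc1c(C)c(OC)c2ccccc2c1OC
F3 | step 12 | [(3E,7E)-9-(1,4-dimethoxy-3-methylnaphthalen-2-yl)-3,7-dimethylnona-3,7-dien-1-yl]dimethyl(propan-2-yloxy)silane | CC(C)O[Si](C)(C)CC/C(C)=C/CC/C(C)=C/Cc1c(C)c(OC)c2ccccc2c1OC
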